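**Plan**

1. Numbering: lindenane numbers in each half, primes for the second half. Cyclopropane = C1–C2–C3. Ring A = cyclopentane C1, C3, C4, C5, C10 with C4=C15H2. Ring B = cyclohexane C5–C10. Ring C = butenolide C7, C8, C11, C12, O. Ring D = central cyclobutane C8, C9, C9', C8'. The molecule is C2-symmetric, so the halves are homotopic.
2. Enabling feature: in ring A the methine C3 is bonded to both C1 and C2 of a two-carbon unit on quaternary C10, and to C4, which already carries the exocyclic methylene. C3 is therefore a latent vinylcarbene and C1–C2 a latent vinyl group. Cutting C3–C1, C3–C2, C3'–C1' and C3'–C2' turns the bis-lindenane into a bis-elemanolide (C10: CH3 and vinyl; C5: isopropenyl oxidised at one CH3).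
3. Further cuts: ring D at C8–C8' and C9–C9' ([2+2] of the C8=C9 γ-alkylidenebutenolide), ring C at C7–C11 and O–C12 (ethyl pyruvate), C10–C1 (vinyl copper reagent). In the forward direction the C4–C7 bond of the pinane cyclobutane is broken.
4. Forward order: ring B is freed from (+)-verbenone, ring C is annulated, ring D is closed by photodimerisation. Last, one flask closes both cyclopropanes and both rings A (four C–C bonds, four rings, four stereocentres) and gives the target directly.
5. Stereochemistry: C5 comes from verbenone, and C10 from conjugate addition anti to the CMe2 bridge. C8/C9 come from α-face head-to-head dimerisation anti to C10–CH3, and C1/C3 from substrate control in the carbene addition.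

Key step: step 8

Remark: (1R,5R)-(+)-verbenone is taken as a commercial single enantiomer. α/β refer to the usual drawing with C10–CH3 β.

**Step 1**
Reactants: 1 (1R,5R)-(+)-verbenone; 2 vinylmagnesium bromide
Product: 3 (1R,4S,5S)-4-ethenyl-4,6,6-trimethylbicyclo[3.1.1]heptan-2-one (vinyl anti to the CMe2 bridge)
Conditions: 2 (1.5 equiv), CuBr·SMe2 (20 mol %), THF, −40 → 0 °C; aq NH4Cl
Reagents that add atoms: none
Why: Copper-catalysed (monovalent copper) 1,4-addition of a vinyl Grignard reagent to a β,β-disubstituted enone, in which the nucleophile enters from the CH2-bridge face, anti to the CMe2 bridge, and so sets quaternary C10 with the vinyl group trans to the future C5 side chain.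

**Step 2**
Reactants: 3
Product: 4 (4S,5S)-5-ethenyl-5-methyl-4-(prop-1-en-2-yl)cyclohex-1-en-1-yl acetate
Conditions: BF3·OEt2, Zn(OAc)2, Ac2O, 0 °C → rt
Reagents that add atoms: acetic anhydride CC(=O)OC(C)=O
Why: Lewis-acid-promoted cyclobutane fragmentation, in which heterolysis of the bond between the α-bridgehead (future C7) and CMe2 (future C4) gives a tertiary cation and a metal enolate that are discharged by proton loss to the isopropenyl group and by O-acetylation to a regiodefined C7=C8 enol acetate, with C5 and C10 untouched.

**Step 3**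
Reactants: 4; 5 ethyl pyruvate
Product: 7 ethyl 2-[(4S,5S)-4-ethenyl-4-methyl-2-oxo-5-(prop-1-en-2-yl)cyclohexyl]-2-hydroxypropanoate (mixture at C7 and C11), via lithium enolate 6 (not isolated)
Conditions: MeLi (2.1 equiv), THF, 0 °C; then 5, −78 °C; aq work-up
Reagents that add atoms: none
Why: Cleavage of the enol acetate with MeLi releases the regiodefined C7 lithium enolate, which undergoes aldol addition to the ketone carbonyl of the pyruvate, and the two new centres (C7, C11) need no control because both become sp2 in step 4.

**Step 4**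
Reactants: 7
Product: 9 (5S,6S)-6-ethenyl-3,6-dimethyl-5-(prop-1-en-2-yl)-5,6-dihydro-1-benzofuran-2(4H)-one (elema-1,3,7(11),8-tetraen-12,8-olide), via 8-hydroxybutenolide 8 (not isolated)
Conditions: p-TsOH·H2O (cat.), benzene, reflux, Dean–Stark
Reagents that add atoms: none
Why: Acid-catalysed dehydration and lactonisation cascade (C7=C11 formation, closure to the hemiketal lactone, loss of water across C8–C9) gives the conjugated γ-alkylidenebutenolide as the thermodynamic sink, and neither C5 nor C10 can epimerise.

**Step 5**
Reactants: 9 (two molecules)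
Product: 10 C2-symmetric head-to-head cis-anti-cis cyclobutane dimer of 9 (new bonds C8–C8' and C9–C9' on the α faces; O8 and H9 β; each half keeps C10 methyl/vinyl and C5 isopropenyl)
Conditions: hν (medium-pressure Hg lamp, Pyrex, λ > 300 nm), degassed n-hexane (0.3 M), 10–15 °C
Reagents that add atoms: none
Why: [2+2] photocyclodimerisation of a γ-alkylidenebutenolide, in which first bonding at C9–C9' leaves two lactone-conjugated oxyallyl radicals at C8/C8' (hence head-to-head), both partners react on the α face anti to the pseudo-axial C10–CH3, an α/α head-to-head union of two homochiral molecules can only be the C2-symmetric cis-anti-cis ring D (this sets C8, C9, C8', C9'), and the pseudo-equatorial vinyl group lies near the nodal plane of C8=C9 and would give only a primary radical on bridging, so it should not outrun dimerisation at this concentration.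

**Step 6**
Reactants: 10
Product: 11 bis-enal (10 with one CH3 of each isopropenyl group, now C3, oxidised to CHO; C5–C(=CH2)–CHO in both halves)
Conditions: SeO2 (2.5 equiv), 1,4-dioxane, 80 °C
Reagents that add atoms: selenium dioxide O=[Se]=O
Why: Riley allylic oxidation (ene reaction, then [2,3]-sigmatropic shift), for which only the electron-rich 1,1-disubstituted isopropenyl groups offer reactive allylic hydrogens (the C10 vinyl has none, C7=C11 is electron-poor), with CH3 attacked in preference to the hindered C5–H methine and no stereocentre affected.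

**Step 7**
Reactants: 11
Product: 12 bis[(E)-N-tosylhydrazone] of 11
Conditions: TsNHNH2 (2.1 equiv), THF–MeOH, 0 °C → rt
Reagents that add atoms: p-toluenesulfonyl hydrazide Cc1ccc(cc1)S(=O)(=O)NN
Why: Simple condensation of an aldehyde with a sulfonyl hydrazide, which for an enal at or below room temperature is faster than conjugate addition and leaves the lactones and all stereocentres alone.

**Step 8**
Reactants: 12
Product: 16 target CNP0265879.1, via dilithium salt 13 (not isolated), via bis-diazoalkane 14 (not isolated), via half-closed diazoalkane 15 (not isolated)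
Conditions: LiOt-Bu (2.2 equiv), 1,4-dioxane, rt; then slow addition to Rh2(OAc)4 (5 mol %), 1,4-dioxane, 70 °C, final 0.005 M
Reagents that add atoms: none
Why: Each lithiated sulfonylhydrazone loses p-toluenesulfinate (Bamford–Stevens reaction) to give a 2-substituted vinyldiazomethane, which Rh2(OAc)4 (divalent rhodium) intercepts with loss of N2 as an electrophilic rhodium vinylcarbene at C3; this adds in a concerted, asynchronous [2+1] manner to the C1=C2 vinyl group on C10, first in one of the homotopic halves (15) and then in the other, so the second addition closes the last ring of the skeleton. The closest known reaction types are the copper- or rhodium-catalysed intramolecular cyclopropanation by alkenylcarbenes generated from enal sulfonylhydrazones and the diazoketone-to-vinyl closure of trans-fused bicyclo[3.1.0]hexanes. In each half the C3–C1 bond closes cyclopentane ring A in the 5-exo sense (C3, C4, C5, C10 and the inner alkene carbon C1) and the C3–C2 bond closes the cyclopropane in the same event, while the carbene carries the C4=C15 methylene in unchanged, so no later olefination is needed. H1 and H3 must be cis because a bicyclo[3.1.0]hexane can only be cis-fused, and their α orientation (C2 on the β face, syn to C10–CH3) should follow from the trans-diequatorial C5/C10 tether together with the vinyl rotamer that turns C2 away from the α face, which is filled by the C9–C9' bond and the other half of the dimer. The step needs chemoselectivity for the vinyl groups over the tetrasubstituted, electron-poor C7=C11 bonds, which are inert to an electrophilic carbene, and it needs rhodium to capture the diazoalkane before 1,5-electrocyclisation to a pyrazole or azine formation, which slow thermal release at high dilution over the catalyst should secure. A 1,2-hydride shift cannot compete, because C3 is flanked only by sp2 C4.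

**Compound list**
1 | (1R,5R)-(+)-verbenone | CC1=CC(=O)[C@@H]2C[C@H]1C2(C)C | starting material
2 | vinylmagnesium bromide | C=C[Mg]Br | starting material
3 | (1R,4S,5S)-4-ethenyl-4,6,6-trimethylbicyclo[3.1.1]heptan-2-one | C=C[C@@]1(C)[C@@H]2C(C)(C)[C@@H](C2)C(=O)C1 | intermediate
4 | (4S,5S)-5-ethenyl-5-methyl-4-(prop-1-en-2-yl)cyclohex-1-en-1-yl acetate | C=C[C@@]1(C)[C@H](C(C)=C)CC=C(OC(C)=O)C1 | intermediate
5 | ethyl pyruvate | CCOC(=O)C(C)=O | starting material
6 | lithium enolate (C7=C8) from 4 | C=C[C@@]1(C)[C@H](C(C)=C)CC=C([O-])C1.[Li+] | intermediate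
7 | pyruvate aldol adduct (C7, C11 unassigned) | C=C[C@@]1(C)[C@H](C(C)=C)CC(C(C)(O)C(=O)OCC)C(=O)C1 | intermediate
8 | 8-hydroxy-elema-1,3,7(11)-trien-12,8-olide (C8 unassigned) | C=C[C@@]1(C)[C@H](C(C)=C)CC2=C(C)C(=O)OC2(O)C1 | intermediate
9 | (5S,6S)-6-ethenyl-3,6-dimethyl-5-(prop-1-en-2-yl)-5,6-dihydro-1-benzofuran-2(4H)-one | C=C[C@@]1(C)[C@H](C(C)=C)CC2=C(C)C(=O)OC2=C1 | intermediate
10 | C2-symmetric head-to-head cis-anti-cis photodimer of 9 | C=C[C@@]1(C)[C@H](C(C)=C)CC2=C(C)C(=O)O[C@]23[C@H]1[C@H]1[C@@](C)(C=C)[C@H](C(C)=C)CC2=C(C)C(=O)O[C@@]213 | intermediate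
11 | bis-enal | C=C[C@@]1(C)[C@H](C(=C)C=O)CC2=C(C)C(=O)O[C@]23[C@H]1[C@H]1[C@@](C)(C=C)[C@H](C(=C)C=O)CC2=C(C)C(=O)O[C@@]213 | intermediate
12 | bis[(E)-N-tosylhydrazone] | C=C[C@@]1(C)[C@H](C(=C)/C=N/NS(=O)(=O)c4ccc(C)cc4)CC2=C(C)C(=O)O[C@]23[C@H]1[C@H]1[C@@](C)(C=C)[C@H](C(=C)/C=N/NS(=O)(=O)c4ccc(C)cc4)CC2=C(C)C(=O)O[C@@]213 | intermediate
13 | dilithium salt of 12 | C=C[C@@]1(C)[C@H](C(=C)/C=N/[N-]S(=O)(=O)c4ccc(C)cc4)CC2=C(C)C(=O)O[C@]23[C@H]1[C@H]1[C@@](C)(C=C)[C@H](C(=C)/C=N/[N-]S(=O)(=O)c4ccc(C)cc4)CC2=C(C)C(=O)O[C@@]213.[Li+].[Li+] | intermediate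
14 | bis(vinyldiazomethane) | C=C[C@@]1(C)[C@H](C(=C)C=[N+]=[N-])CC2=C(C)C(=O)O[C@]23[C@H]1[C@H]1[C@@](C)(C=C)[C@H](C(=C)C=[N+]=[N-])CC2=C(C)C(=O)O[C@@]213 | intermediate
15 | half-closed compound (one lindenane half, one seco diazo half) | C=C1[C@H]2C[C@H]2[C@@]2(C)[C@H]1CC1=C(C)C(=O)O[C@]13[C@H]2[C@H]1[C@@](C)(C=C)[C@H](C(=C)C=[N+]=[N-])CC2=C(C)C(=O)O[C@@]213 | intermediate
16 | CNP0265879.1 | C=C1[C@H]2C[C@H]2[C@@]2(C)[C@H]1CC1=C(C)C(=O)O[C@]13[C@H]2[C@H]1[C@@]2(C)[C@@H]4C[C@@H]4C(=C)[C@@H]2CC2=C(C)C(=O)O[C@@]213 | target

Total step count: 8. Longest linear sequence: 8 steps (from 1).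

**Steps most likely to fail**

Step 8. The diazoalkane may be drained by 1,5-electrocyclisation or azine formation before the metal captures it. The second closure may also lag behind the first and leave the material half-closed. The fallback sets out from 11 and comes back at 16. It generates the vinylcarbenoid without any diazo compound, by reductive deoxygenation of each enal with Zn(Hg) and 1,2-bis(chlorodimethylsilyl)ethane in Et2O at reflux, with slow addition of 11. The organozinc vinylcarbenoid at C3 then cyclopropanates the C10 vinyl group in the same intramolecular sense. This fallback makes no compound outside the list (F0).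

Step 5. The excited C8=C9 bond may be consumed by an intramolecular 1,2-shift of the C10 vinyl group (di-π-methane type) before two molecules meet. Face and orientation control may also erode. The fallback sets out from 3 and comes back at 10. The vinyl group is masked before any chromophore exists:
- Radical anti-Markovnikov addition of PhSH (AIBN, toluene, 80 °C) to 3 gives the 2-(phenylsulfanyl)ethyl ketone F1.
- The operations of steps 2, 3 and 4 then give the sulfide enol acetate F2, the sulfide pyruvate aldol F3 and the sulfide butenolide F4.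
- Irradiation as in step 5 gives the bis-sulfide dimer F5, whose C10 bears only saturated groups.
- mCPBA (2 equiv, CH2Cl2, −78 °C) gives the bis-sulfoxide F6.
- Thermal syn-elimination (toluene, CaCO3, 110 °C) unveils both vinyl groups and gives 10.

Step 6. The oxidation may stall at the allylic alcohol level in one or both halves, or stray to C5–H or other allylic positions, so that the twofold conversion is not clean. The fallback sets out from 10 and comes back at 11. Ene-type allylic chlorination of the more nucleophilic isopropenyl groups with HOCl (Ca(OCl)2, solid CO2, CH2Cl2–H2O, 0 °C) gives the bis(2-chloromethylallyl) dimer F7. Kornblum oxidation (DMSO, NaHCO3, NaI cat., 80 °C) then converts both CH2Cl groups into the aldehydes of 11.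

**Further compounds**
F0 | step 8 | none | none
F1 | step 5 | (1R,4S,5R)-4,6,6-trimethyl-4-[2-(phenylsulfanyl)ethyl]bicyclo[3.1.1]heptan-2-one | c3ccccc3SCC[C@@]1(C)[C@@H]2C(C)(C)[C@@H](C2)C(=O)C1
F2 | step 5 | sulfide enol acetate (4 with CH2CH2SPh in place of vinyl) | c3ccccc3SCC[C@@]1(C)[C@H](C(C)=C)CC=C(OC(C)=O)C1
F3 | step 5 | sulfide pyruvate aldol (7 with CH2CH2SPh in place of vinyl) | c3ccccc3SCC[C@@]1(C)[C@H](C(C)=C)CC(C(C)(O)C(=O)OCC)C(=O)C1
F4 | step 5 | sulfide butenolide (9 with CH2CH2SPh in place of vinyl) | c3ccccc3SCC[C@@]1(C)[C@H](C(C)=C)CC2=C(C)C(=O)OC2=C1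
F5 | step 5 | bis-sulfide dimer (10 with CH2CH2SPh in place of both vinyl groups) | c4ccccc4SCC[C@@]1(C)[C@H](C(C)=C)CC2=C(C)C(=O)O[C@]23[C@H]1[C@H]1[C@@](C)(CCSc4ccccc4)[C@H](C(C)=C)CC2=C(C)C(=O)O[C@@]213
F6 | step 5 | bis-sulfoxide of F5 (sulfur centres unassigned) | c4ccccc4S(=O)CC[C@@]1(C)[C@H](C(C)=C)CC2=C(C)C(=O)O[C@]23[C@H]1[C@H]1[C@@](C)(CCS(=O)c4ccccc4)[C@H](C(C)=C)CC2=C(C)C(=O)O[C@@]213
F7 | step 6 | bis(2-chloromethylallyl) dimer | C=C[C@@]1(C)[C@H](C(=C)CCl)CC2=C(C)C(=O)O[C@]23[C@H]1[C@H]1[C@@](C)(C=C)[C@H](C(=C)CCl)CC2=C(C)C(=O)O[C@@]213
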